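Thiocladospolide F is C2-symmetric: two identical (2S,5S,11R) 12-membered lactone rings share one sulfur at C2. Each C2–S bond lies β to a C4 ketone, so the sulfide is assembled last from sulfide ion and two molecules of one enone macrolide. Everything rests on closing that ring at C7–C8, the centre of the unfunctionalised C6–C10 pentamethylene bridge, remote from all stereocentres. One-pot ring-closing metathesis/hydrogenation of an open-chain diene ester closes the ring, erases alkene geometry and frees the C5 hydroxyl. In this precursor the C2=C3 enone is masked as a β-sulfonyl ketone, which blocks competing metathesis and reduction and later departs as sulfinate.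

Key step: step 7

Remark on the chemistry: both halves of the structure read as 2S,5S,11R. In each ring C1 is the lactone carbonyl, C2 the sulfur-bearing carbon, C3 the methylene, C4 the ketone, C5 the carbinol carbon, C6–C10 the five methylenes, C11 the oxygen-bearing methine and C12 its methyl group. Open-chain precursors carry the same numbers.

Step 1
Reactants: 1 (R)-propylene oxide
Product: 2 (R)-hex-5-en-2-ol
Conditions: allylMgBr, CuI (10 mol %), THF, −30 → 0 °C; aq NH4Cl
Reagents that add atoms: allylmagnesium bromide, C=CC[Mg]Br
Why: Copper-catalysed SN2 epoxide opening by a Grignard reagent occurs at the unsubstituted carbon, so the C–O bond of the stereocentre is never broken and C11 (R) is taken unchanged from the chiral pool.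

Step 2
Reactants: 3 furfural
Product: 4 (S)-1-(furan-2-yl)but-3-en-1-ol
Conditions: (S)-BINOL (10 mol %), Ti(OiPr)4 (10 mol %), 4 Å MS, allylSnBu3, CH2Cl2, −20 °C; aq NaHCO3
Reagents that add atoms: allyltributylstannane, C=CC[Sn](CCCC)(CCCC)CCCC
Why: Keck asymmetric allylation, well established for furfural: the (S)-BINOL–titanium Lewis acid exposes one aldehyde face to the allylstannane and thereby sets the S configuration of the future C5.

Step 3
Reactants: 4 (S)-1-(furan-2-yl)but-3-en-1-ol
Product: 5 2-[(S)-1-(benzyloxy)but-3-en-1-yl]furan
Conditions: NaH, BnBr, TBAI (cat.), THF, 0 °C → rt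
Reagents that add atoms: benzyl bromide, BrCc1ccccc1
Why: Williamson ether synthesis on the alkoxide leaves the C–O bond at the stereocentre intact and installs a group that blocks the Achmatowicz pathway in step 4 and falls off during the hydrogenation of step 7.

Step 4
Reactants: 5 2-[(S)-1-(benzyloxy)but-3-en-1-yl]furan
Product: 8 (S,E)-5-(benzyloxy)-4-oxoocta-2,7-dienoic acid, via Z-enal 6 (not isolated), via E-enal 7 (not isolated)
Conditions: NBS (1.05 equiv), NaHCO3, acetone–H2O, −15 °C; pyridine, rt; crude enal: NaClO2, NaH2PO4, 2-methyl-2-butene, t-BuOH–H2O, 0 °C → rt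
Reagents that add atoms: water, O; sodium chlorite, [Na+].[O-]Cl=O
Why: Oxidative furan ring opening with NBS in wet acetone (the electron-rich furan reacts far faster than the terminal alkene) gives the Z-ene-dicarbonyl, pyridine isomerises it to the E-enal by reversible conjugate addition, and Pinnick oxidation with a hypochlorite scavenger then delivers the acid without touching C5 or the vinyl group.

Step 5
Reactants: 8 (S,E)-5-(benzyloxy)-4-oxoocta-2,7-dienoic acid; 2 (R)-hex-5-en-2-ol
Product: 9 (R)-hex-5-en-2-yl (S,E)-5-(benzyloxy)-4-oxoocta-2,7-dienoate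
Conditions: DCC, DMAP (10 mol %), CH2Cl2, 0 °C → rt
Reagents that add atoms: none
Why: Steglich esterification activates the acid and not the alcohol, so C11 keeps its R configuration and the E-ene-dione survives the mild, nearly neutral conditions.

Step 6
Reactants: 9 (R)-hex-5-en-2-yl (S,E)-5-(benzyloxy)-4-oxoocta-2,7-dienoate
Product: 10 (R)-hex-5-en-2-yl (5S)-5-(benzyloxy)-4-oxo-2-(p-tolylsulfonyl)oct-7-enoate (both C2 epimers)
Conditions: p-TolSO2H (1.2 equiv, freshly liberated from its sodium salt), CH2Cl2, rt, Ar, dark
Reagents that add atoms: p-toluenesulfinic acid, Cc1ccc(cc1)S(=O)O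
Why: Conjugate (sulfa-Michael type) addition of the soft sulfur of a sulfinic acid to the ene-dione occurs at C2, β to the more strongly activating ketone, leaves the unactivated vinyl groups alone, and the new C2 centre may form as both epimers because step 8 erases it.

Step 7
Reactants: 10 (R)-hex-5-en-2-yl (5S)-5-(benzyloxy)-4-oxo-2-(p-tolylsulfonyl)oct-7-enoate (both C2 epimers)
Product: 12 (5S,11R)-5-hydroxy-4-oxo-2-(p-tolylsulfonyl)dodecan-11-olide (both C2 epimers), via cycloalkene 11 (not isolated)
Conditions: Hoveyda–Grubbs II (5 mol %, two portions), EtOAc (1 mM), 60 °C, Ar sparge; concentrate in the same flask to 0.05 M, 10% Pd/C, H2 (1 atm), rt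
Reagents that add atoms: none
Why: The phosphine-free ruthenium alkylidene loads onto the unhindered C8 vinyl group of the hexenyl arm and undergoes intramolecular [2+2] cycloaddition/cycloreversion with the C7 vinyl group (Chauvin cycle), expelling ethylene that the argon stream removes, after which palladium-catalysed hydrogenation in the same flask saturates C7=C8 and hydrogenolyses the benzyl ether. The closest known reaction type is macrocyclic ring-closing metathesis of ω-alkenyl alkenoates to 12-membered lactones followed by hydrogenation. The one ring closed is the 12-membered oxacyclododecane ring, formed by end-to-end macrocyclisation of the only two terminal alkenes, so no smaller ring is available as an alternative. No stereocentre is created: the E/Z mixture at C7=C8 converges on one alkane, C5 and C11 are not touched, and both C2 epimers are carried on because step 8 erases that centre. The step needs chemoselectivity for the terminal alkenes and cyclisation over oligomerisation: saturation of C2–C3 by the sulfone removes the enone that could otherwise close a cyclopentenone with C7 or be reduced by hydrogen, while high dilution, the Z ester conformer, the sp2 C4 and the branching at C2, C5 and C11 favour the folded chain. The neutral, phosphine-free medium keeps the base-labile β-sulfonyl ketone intact, and sulfones do not poison ruthenium or palladium.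

Step 8
Reactants: 12 (5S,11R)-5-hydroxy-4-oxo-2-(p-tolylsulfonyl)dodecan-11-olide (both C2 epimers, two equivalents)
Product: 15 thiocladospolide F, via enone 13 (not isolated), via thiol 14 (not isolated)
Conditions: Na2S·9H2O (0.5 equiv, slow addition), degassed THF–H2O, 0 °C → rt
Reagents that add atoms: sodium sulfide, [Na+].[Na+].[S-2]
Why: Base-induced E1cB loss of sulfinate from either C2 epimer unveils the E-enone 13, and a biomimetic double sulfa-Michael addition (hydrosulfide, then the thiolate of 14) follows in which the transannular C6–C10 chain blocks the inner face of the enone standing perpendicular to the ring, so sulfur should enter both rings from the peripheral C2 Si face fixed by the C5 and C11 centres to give 2S,2'S, the reversibility of the addition allowing correction towards the more stable adduct.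

Compound list
1 | (R)-propylene oxide | C[C@@H]1CO1 | starting material
2 | (R)-hex-5-en-2-ol | C[C@@H](O)CCC=C | intermediate
3 | furfural | O=Cc1ccco1 | starting material
4 | (S)-1-(furan-2-yl)but-3-en-1-ol | C=CC[C@H](O)c1ccco1 | intermediate
5 | 2-[(S)-1-(benzyloxy)but-3-en-1-yl]furan | C=CC[C@H](OCc1ccccc1)c1ccco1 | intermediate
6 | (S,Z)-5-(benzyloxy)-4-oxoocta-2,7-dienal | C=CC[C@H](OCc1ccccc1)C(=O)/C=C\C=O | intermediate
7 | (S,E)-5-(benzyloxy)-4-oxoocta-2,7-dienal | C=CC[C@H](OCc1ccccc1)C(=O)/C=C/C=O | intermediate
8 | (S,E)-5-(benzyloxy)-4-oxoocta-2,7-dienoic acid | C=CC[C@H](OCc1ccccc1)C(=O)/C=C/C(=O)O | intermediate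
9 | (R)-hex-5-en-2-yl (S,E)-5-(benzyloxy)-4-oxoocta-2,7-dienoate | C=CC[C@H](OCc1ccccc1)C(=O)/C=C/C(=O)O[C@H](C)CCC=C | intermediate
10 | (R)-hex-5-en-2-yl (5S)-5-(benzyloxy)-4-oxo-2-(p-tolylsulfonyl)oct-7-enoate, both C2 epimers | C=CC[C@H](OCc1ccccc1)C(=O)CC(C(=O)O[C@H](C)CCC=C)S(=O)(=O)c1ccc(C)cc1 | intermediate
11 | (5S,11R)-5-(benzyloxy)-4-oxo-2-(p-tolylsulfonyl)dodec-7-en-11-olide, E/Z at C7=C8, both C2 epimers | C[C@@H]1CCC=CC[C@H](OCc2ccccc2)C(=O)CC(S(=O)(=O)c2ccc(C)cc2)C(=O)O1 | intermediate
12 | (5S,11R)-5-hydroxy-4-oxo-2-(p-tolylsulfonyl)dodecan-11-olide, both C2 epimers | C[C@@H]1CCCCC[C@H](O)C(=O)CC(S(=O)(=O)c2ccc(C)cc2)C(=O)O1 | intermediate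
13 | (2E,5S,11R)-5-hydroxy-4-oxododec-2-en-11-olide | C[C@@H]1CCCCC[C@H](O)C(=O)/C=C/C(=O)O1 | intermediate
14 | (2S,5S,11R)-5-hydroxy-2-mercapto-4-oxododecan-11-olide | C[C@@H]1CCCCC[C@H](O)C(=O)C[C@H](S)C(=O)O1 | intermediate
15 | thiocladospolide F, bis[(2S,5S,11R)-5-hydroxy-4-oxododecan-11-olid-2-yl] sulfide | C[C@@H]1CCCCC[C@H](O)C(=O)C[C@H](S[C@H]2CC(=O)[C@@H](O)CCCCC[C@@H](C)OC2=O)C(=O)O1 | target

Total step count: 8. Longest linear sequence: 7 steps (steps 2–8, from furfural).

Steps most likely to fail

Step 7.
- **What may go wrong:** Sulfinate may be lost by β-elimination during the slow closure of the 12-membered ring, which would expose the ene-dione to the hydrogenation stage. Oligomerisation may also compete with cyclisation.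
- **Fallback:** The sulfone mask is given up and the thioether bridge itself protects the enone. The fallback sets out from 9.
  - Ring-closing metathesis of the unmasked triene should give (2E,5S,11R)-5-(benzyloxy)-4-oxododeca-2,7-dien-11-olide F1. The electron-poor 1,2-disubstituted C2=C3 alkene could react only by releasing an ester-substituted carbene, so it should stay a spectator.
  - Half an equivalent of sodium sulfide then gives bis[(2S,5S,11R)-5-(benzyloxy)-4-oxododec-7-en-11-olid-2-yl] sulfide F2.
  - Diimide from potassium azodicarboxylate and acetic acid, which sulfur does not poison, saturates both C7=C8 bonds to give bis[(2S,5S,11R)-5-(benzyloxy)-4-oxododecan-11-olid-2-yl] sulfide F3.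
  - BCl3 with pentamethylbenzene as cation scavenger at −78 °C removes both benzyl groups, and the route is rejoined at 15.

Step 8.
- **What may go wrong:** Facial selectivity may be poor in one or both C–S bond formations. The reaction may stall at the thiol stage. The transiently basic medium may epimerise C5.
- **Fallback:** The cascade is replaced by a stepwise, catalyst-controlled assembly that sets out from 12.
  - Triethylamine in CH2Cl2 gives the enone 13, which is isolated.
  - Thioacetic acid is added under a bifunctional cinchona-alkaloid squaramide catalyst, using the pseudoenantiomer matched to Si-face delivery. This gives (2S,5S,11R)-2-(acetylthio)-5-hydroxy-4-oxododecan-11-olide F4, which can be purified to one isomer.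
  - Acidic methanolysis (AcCl in MeOH), under which loss of sulfur by retro-Michael reaction cannot start, frees thiol 14.
  - Thiol 14 is added to a second equivalent of 13 under the same catalyst, and the route is rejoined at 15.

Step 4.
- **What may go wrong:** Bromohydrin formation may compete at the terminal alkene. Z→E isomerisation may be incomplete, in which case the Z-acid closes to its cyclic pseudo-acid and does not couple in step 5.
- **Fallback:** The fallback is halogen-free and sets out from 5.
  - Dye-sensitised photooxygenation (O2, TPP, hν, CH2Cl2, −78 °C, then iPr2NEt; [4+2] addition and Kornblum–DeLaMare opening) gives 5-[(S)-1-(benzyloxy)but-3-en-1-yl]-5-hydroxyfuran-2(5H)-one F5, the ring tautomer of the Z-keto acid.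
  - A Mitsunobu reaction alkylates its open-chain carboxylate with (S)-hex-5-en-2-ol F6, which is made from (S)-propylene oxide as in step 1. Inversion at C11 gives (R)-hex-5-en-2-yl (S,Z)-5-(benzyloxy)-4-oxoocta-2,7-dienoate F7.
  - The sulfinic acid addition of step 6 erases the alkene geometry, and the route is rejoined at 10.

Further compounds
F1 | step 7 | (2E,5S,11R)-5-(benzyloxy)-4-oxododeca-2,7-dien-11-olide, E/Z at C7=C8 | C[C@@H]1CCC=CC[C@H](OCc2ccccc2)C(=O)/C=C/C(=O)O1
F2 | step 7 | bis[(2S,5S,11R)-5-(benzyloxy)-4-oxododec-7-en-11-olid-2-yl] sulfide | C[C@@H]1CCC=CC[C@H](OCc2ccccc2)C(=O)C[C@H](S[C@H]2CC(=O)[C@@H](OCc3ccccc3)CC=CCC[C@@H](C)OC2=O)C(=O)O1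
F3 | step 7 | bis[(2S,5S,11R)-5-(benzyloxy)-4-oxododecan-11-olid-2-yl] sulfide | C[C@@H]1CCCCC[C@H](OCc2ccccc2)C(=O)C[C@H](S[C@H]2CC(=O)[C@@H](OCc3ccccc3)CCCCC[C@@H](C)OC2=O)C(=O)O1
F4 | step 8 | (2S,5S,11R)-2-(acetylthio)-5-hydroxy-4-oxododecan-11-olide | C[C@@H]1CCCCC[C@H](O)C(=O)C[C@H](SC(C)=O)C(=O)O1
F5 | step 4 | 5-[(S)-1-(benzyloxy)but-3-en-1-yl]-5-hydroxyfuran-2(5H)-one | C=CC[C@H](OCc1ccccc1)C1(O)C=CC(=O)O1
F6 | step 4 | (S)-hex-5-en-2-ol | C[C@H](O)CCC=C
F7 | step 4 | (R)-hex-5-en-2-yl (S,Z)-5-(benzyloxy)-4-oxoocta-2,7-dienoate | C=CC[C@H](OCc1ccccc1)C(=O)/C=C\C(=O)O[C@H](C)CCC=C
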